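The isoflavone is cut at C3–C4 and O1–C2 of the pyranone (ring C), giving a ring A salicylaldehyde and a ring B silylalkyne that already stand at the chromone oxidation level. One rhodium-catalysed oxidative annulation forms both bonds and closes ring C. It exploits the ortho pairing of the future O1 hydroxyl with the formyl carbon (future C4), which guides rhodium into the aldehyde C–H bond, and the C2=C3 unit, which maps onto an alkyne whose silyl group occupies C2 and forces ring B onto C3. The precursor is 6-hydroxy-2,4-dimethoxy-3-prenylbenzaldehyde; its 2-methoxy group becomes the chelated C5 oxygen and is freed in the last step.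

Key step: step 5

Assumption: the target has no stereocentre and its only alkene carries two identical methyl groups, so no stereochemical element has to be set.

Structure check: in aldehyde 7 the formyl carbon becomes C4, C1 becomes C4a, C6 (OH) becomes C8a with O1, C5 becomes C8, C4 (OMe) becomes C7, C3 (prenyl) becomes C6 and C2 (OMe) becomes C5. Compounds 7, 10 and 11 map atom for atom onto the target, so no structural correction is needed. "Prenyl" means 3-methylbut-2-en-1-yl throughout.

Step 1
Reactants: 1 1,3-dimethoxybenzene; 2 prenyl bromide (1-bromo-3-methylbut-2-ene)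
Product: 4 1,3-dimethoxy-2-(3-methylbut-2-en-1-yl)benzene, via 2,6-dimethoxyphenyllithium 3 (not isolated)
Conditions: n-BuLi, THF, 0 °C to rt; then CuI (10 mol%), 2, −20 °C to rt
Reagents that add atoms: n-butyllithium, [Li]CCCC (lithium of intermediate 3 only)
Why: Directed ortho-metalation: both methoxy groups steer n-BuLi to the C2 hydrogen between them, and copper-catalysed allylic substitution of the resulting aryllithium on the primary prenyl bromide should give the linear (SN2) prenyl arene.

Step 2
Reactants: 4 1,3-dimethoxy-2-(3-methylbut-2-en-1-yl)benzene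
Product: 6 3,5-dimethoxy-4-(3-methylbut-2-en-1-yl)phenol, via aryl pinacol boronate 5 (not isolated)
Conditions: [Ir(OMe)(cod)]2 (1.5 mol%), dtbpy (3 mol%), B2pin2 (1.0 equiv), THF, 60 °C; then 30% H2O2, aq NaOH, THF, 0 °C; aq NH4Cl
Reagents that add atoms: bis(pinacolato)diboron, CC1(C)OB(OC1(C)C)B1OC(C)(C)C(C)(C)O1 (boryl group of intermediate 5 only); hydrogen peroxide, OO (phenol oxygen of 6)
Why: Iridium-catalysed C–H borylation is sterically controlled and should select the one ring hydrogen with no ortho substituent (para to the prenyl group) while leaving the trisubstituted alkene alone, and alkaline peroxide oxidation of the C–B bond (1,2-aryl shift from boron to oxygen) then gives the phenol.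

Step 3
Reactants: 6 3,5-dimethoxy-4-(3-methylbut-2-en-1-yl)phenol
Product: 7 6-hydroxy-2,4-dimethoxy-3-(3-methylbut-2-en-1-yl)benzaldehyde
Conditions: MgCl2, Et3N, (CH2O)n, MeCN, reflux; cold dilute aq HCl work-up
Reagents that add atoms: paraformaldehyde as formaldehyde, C=O
Why: Casnati–Skattebøl ortho-formylation: the magnesium phenoxide delivers formaldehyde to the carbon next to the hydroxyl and a second formaldehyde oxidises the benzylic alkoxide by hydride transfer, and since the two ortho positions are equivalent by symmetry and the para position is blocked only one aldehyde can form.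

Step 4
Reactants: 8 1-bromo-2,4,5-trimethoxybenzene; 9 ethynyltrimethylsilane
Product: 10 trimethyl[(2,4,5-trimethoxyphenyl)ethynyl]silane
Conditions: Pd(PhCN)2Cl2 (3 mol%), [HP(t-Bu)3]BF4 (6 mol%), CuI (2 mol%), i-Pr2NH, dioxane, rt to 45 °C
Reagents that add atoms: none
Why: Sonogashira coupling: the bulky electron-rich phosphine lets zerovalent palladium add to the electron-rich aryl bromide near room temperature, the copper acetylide of 9 transmetalates and reductive elimination gives the arylalkyne with the silyl group untouched.

Step 5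
Reactants: 7 6-hydroxy-2,4-dimethoxy-3-(3-methylbut-2-en-1-yl)benzaldehyde; 10 trimethyl[(2,4,5-trimethoxyphenyl)ethynyl]silane
Product: 11 5,7-dimethoxy-6-(3-methylbut-2-en-1-yl)-3-(2,4,5-trimethoxyphenyl)-2-(trimethylsilyl)-4H-chromen-4-one
Conditions: [(C5Me5)Rh(MeCN)3](SbF6)2 (5 mol%), Cu(OAc)2 (2.2 equiv), DCE, 80–100 °C, Ar
Reagents that add atoms: none
Why: After O–H metalation of 7 by the trivalent rhodium acetate, the metal cleaves the neighbouring formyl C–H bond and a five-membered acyl rhodacycle results; 10 then undergoes migratory insertion into the Rh–C(acyl) bond (C4–C3), and the seven-membered oxa-rhodacycle collapses by C–O reductive elimination (O1–C2) to 11 and monovalent rhodium, which Cu(OAc)2 returns to the trivalent state. The closest known reaction type is the rhodium-catalysed oxidative [4+2] annulation of salicylaldehydes with internal alkynes to 2,3-disubstituted chromones. Ring C, the six-membered pyranone, is closed by intermolecular carbometalation followed by intramolecular C–O bond-forming reductive elimination, with O1, C8a, C4a and C4 supplied by 7 and C2 and C3 by 10. No stereocentre is formed. The step needs one orientation of insertion, silicon on the rhodium-bound carbon (future C2), and this should be secured by the general tendency of silylalkynes to place the silyl-bearing carbon on the metal in related palladium and rhodium indole and isoquinolone annulations, reinforced by polarisation of the alkyne through the donor arene and the beta-silicon effect. The single free hydroxyl of 7 allows only one ring closure, and because ring C is born unsaturated no later oxidation has to be carried out beside the prenyl alkene.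

Step 6
Reactants: 11 5,7-dimethoxy-6-(3-methylbut-2-en-1-yl)-3-(2,4,5-trimethoxyphenyl)-2-(trimethylsilyl)-4H-chromen-4-one
Product: 12 5,7-dimethoxy-6-(3-methylbut-2-en-1-yl)-3-(2,4,5-trimethoxyphenyl)-4H-chromen-4-one
Conditions: TBAF (1.2 equiv), wet THF, 0 °C to rt
Reagents that add atoms: none
Why: Fluoride-mediated protodesilylation: fluoride adds to silicon and the C2–Si bond breaks with protonation by water, the developing sp2 carbanion being stabilised by the adjacent ring oxygen as in the desilylation of 2-silylbenzofurans and 2-silylindoles, while the aryl methyl ethers and the alkene are inert.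

Step 7
Reactants: 12 5,7-dimethoxy-6-(3-methylbut-2-en-1-yl)-3-(2,4,5-trimethoxyphenyl)-4H-chromen-4-one
Product: 13 5-hydroxy-7-methoxy-6-(3-methylbut-2-en-1-yl)-3-(2,4,5-trimethoxyphenyl)-4H-chromen-4-one (CNP0525254.0)
Conditions: MgI2·OEt2 (3 equiv), THF, 60 °C; aq NH4Cl
Reagents that add atoms: none
Why: Chelation-directed ether cleavage: MgI2 bridges the C4 carbonyl and the peri C5 methoxy oxygen in a six-membered chelate and iodide removes that methyl group by SN2 attack, whereas the four other methoxy groups cannot form such a chelate and the aprotic magnesium phenoxide does not add to the neighbouring prenyl alkene.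

Compound list
1 | 1,3-dimethoxybenzene | COc1cccc(OC)c1 | starting material
2 | prenyl bromide (1-bromo-3-methylbut-2-ene) | CC(C)=CCBr | starting material
3 | 2,6-dimethoxyphenyllithium | [Li]c1c(OC)cccc1OC | intermediate (not isolated)
4 | 1,3-dimethoxy-2-(3-methylbut-2-en-1-yl)benzene | COc1cccc(OC)c1CC=C(C)C | intermediate
5 | 2-[3,5-dimethoxy-4-(3-methylbut-2-en-1-yl)phenyl]-4,4,5,5-tetramethyl-1,3,2-dioxaborolane | COc1cc(B2OC(C)(C)C(C)(C)O2)cc(OC)c1CC=C(C)C | intermediate (not isolated)
6 | 3,5-dimethoxy-4-(3-methylbut-2-en-1-yl)phenol | COc1cc(O)cc(OC)c1CC=C(C)C | intermediate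
7 | 6-hydroxy-2,4-dimethoxy-3-(3-methylbut-2-en-1-yl)benzaldehyde | COc1cc(O)c(C=O)c(OC)c1CC=C(C)C | intermediate
8 | 1-bromo-2,4,5-trimethoxybenzene | COc1cc(OC)c(Br)cc1OC | starting material
9 | ethynyltrimethylsilane | C#C[Si](C)(C)C | starting material
10 | trimethyl[(2,4,5-trimethoxyphenyl)ethynyl]silane | COc1cc(OC)c(C#C[Si](C)(C)C)cc1OC | intermediate
11 | 5,7-dimethoxy-6-(3-methylbut-2-en-1-yl)-3-(2,4,5-trimethoxyphenyl)-2-(trimethylsilyl)-4H-chromen-4-one | COc1cc(OC)c(-c2c([Si](C)(C)C)oc3cc(OC)c(CC=C(C)C)c(OC)c3c2=O)cc1OC | intermediate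
12 | 5,7-dimethoxy-6-(3-methylbut-2-en-1-yl)-3-(2,4,5-trimethoxyphenyl)-4H-chromen-4-one | COc1cc(OC)c(-c2coc3cc(OC)c(CC=C(C)C)c(OC)c3c2=O)cc1OC | intermediate
13 | 5-hydroxy-7-methoxy-6-(3-methylbut-2-en-1-yl)-3-(2,4,5-trimethoxyphenyl)-4H-chromen-4-one | COc1cc(OC)c(-c2coc3cc(OC)c(CC=C(C)C)c(O)c3c2=O)cc1OC | target

Total steps: 7. Longest linear sequence: 6 (steps 1, 2, 3, 5, 6, 7).

Steps most likely to fail

1. Step 5. The alkyne may insert in the reverse orientation and carry ring B to C2. The alkynyl silyl group may be lost before insertion, or turnover may stall with two hindered, electron-rich partners. Loss of the C2 silyl group after ring closure is harmless, since it leads to 12. The fallback replaces the annulation by cross-coupling on a preformed chromone; it sets out from aldehyde 7 and comes back at 12. Addition of MeMgBr (3 equiv, THF, 0 °C) should give the racemic secondary benzylic alcohol F1. MnO2 in CH2Cl2 should then give the ortho-hydroxyacetophenone F2, and Me2NCH(OMe)2 at 90 °C the enaminone F3. I2 and pyridine in CHCl3 should convert F3 into the 3-iodochromone F4 by iodination and cyclisation with loss of dimethylamine. Suzuki coupling of F4 with purchased (2,4,5-trimethoxyphenyl)boronic acid (Pd(dppf)Cl2, Na2CO3, DME/H2O, 80 °C) then gives 12 with no question of orientation.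

2. Step 2. Iridium boryl or hydride species may hydroborate or isomerise the prenyl alkene, borylation may occur next to a methoxy group, or the electron-rich phenol may be over-oxidised by peroxide. The fallback puts the phenol oxygen in place before the alkene arrives; it sets out from prenyl bromide 2 and comes back at phenol 6. Purchased 3,5-dimethoxyphenol F5 is silylated (TIPSCl, imidazole, DMF) to the triisopropylsilyl ether F6. n-BuLi in THF at 0 °C should lithiate between the two methoxy groups, since the bulky silyloxy group is a poor director, to give the aryllithium F7. Alkylation with 2 (CuI cat.) gives the prenylated silyl ether F8, and TBAF in THF releases 6.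

3. Step 7. The freed C5 hydroxyl or hydrogen iodide may add across the neighbouring prenyl alkene during reaction or work-up, or the ether cleavage may be incomplete or unselective. The fallback avoids methyl ether cleavage: the two oxygens flanking the prenyl group are carried as acetals and the C7 methyl group is put on last. It sets out from prenyl bromide 2 and alkyne 10 and comes back at target 13.
   - Commercial 1,3-bis(methoxymethoxy)benzene F9 is lithiated between the acetal oxygens (n-BuLi, THF, 0 °C) to the aryllithium F10 and alkylated with 2 (CuI cat.) to the 2-prenyl bis-acetal F11.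
   - Iridium-catalysed borylation as in step 2 gives the pinacol boronate F12, and alkaline H2O2 gives the phenol F13.
   - MgCl2, Et3N and (CH2O)n give the salicylaldehyde F14, and annulation with 10 under the conditions of step 5 gives the 2-silylchromone F15.
   - TBAF gives the bis-acetal isoflavone F16, and dilute HCl in MeOH at 40 °C, the usual mild acetal hydrolysis for prenylated polyphenols, gives the 5,7-dihydroxyisoflavone F17.
   - K2CO3 and MeI (1.05 equiv) in acetone methylate only the more acidic, non-chelated C7 hydroxyl and give 13.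

Further compounds
F1 | step 5 | 2-(1-hydroxyethyl)-3,5-dimethoxy-4-(3-methylbut-2-en-1-yl)phenol (racemic) | COc1cc(O)c(C(C)O)c(OC)c1CC=C(C)C
F2 | step 5 | 1-[6-hydroxy-2,4-dimethoxy-3-(3-methylbut-2-en-1-yl)phenyl]ethan-1-one | COc1cc(O)c(C(C)=O)c(OC)c1CC=C(C)C
F3 | step 5 | (E)-3-(dimethylamino)-1-[6-hydroxy-2,4-dimethoxy-3-(3-methylbut-2-en-1-yl)phenyl]prop-2-en-1-one | COc1cc(O)c(C(=O)/C=C/N(C)C)c(OC)c1CC=C(C)C
F4 | step 5 | 3-iodo-5,7-dimethoxy-6-(3-methylbut-2-en-1-yl)-4H-chromen-4-one | COc1cc2occ(I)c(=O)c2c(OC)c1CC=C(C)C
F5 | step 2 | 3,5-dimethoxyphenol (purchased) | COc1cc(O)cc(OC)c1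
F6 | step 2 | (3,5-dimethoxyphenoxy)tri(propan-2-yl)silane | COc1cc(O[Si](C(C)C)(C(C)C)C(C)C)cc(OC)c1
F7 | step 2 | [2,6-dimethoxy-4-(triisopropylsilyloxy)phenyl]lithium | [Li]c1c(OC)cc(O[Si](C(C)C)(C(C)C)C(C)C)cc1OC
F8 | step 2 | [3,5-dimethoxy-4-(3-methylbut-2-en-1-yl)phenoxy]tri(propan-2-yl)silane | COc1cc(O[Si](C(C)C)(C(C)C)C(C)C)cc(OC)c1CC=C(C)C
F9 | step 7 | 1,3-bis(methoxymethoxy)benzene (purchased) | COCOc1cccc(OCOC)c1
F10 | step 7 | [2,6-bis(methoxymethoxy)phenyl]lithium | [Li]c1c(OCOC)cccc1OCOC
F11 | step 7 | 1,3-bis(methoxymethoxy)-2-(3-methylbut-2-en-1-yl)benzene | COCOc1cccc(OCOC)c1CC=C(C)C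
F12 | step 7 | 2-[3,5-bis(methoxymethoxy)-4-(3-methylbut-2-en-1-yl)phenyl]-4,4,5,5-tetramethyl-1,3,2-dioxaborolane | COCOc1cc(B2OC(C)(C)C(C)(C)O2)cc(OCOC)c1CC=C(C)C
F13 | step 7 | 3,5-bis(methoxymethoxy)-4-(3-methylbut-2-en-1-yl)phenol | COCOc1cc(O)cc(OCOC)c1CC=C(C)C
F14 | step 7 | 6-hydroxy-2,4-bis(methoxymethoxy)-3-(3-methylbut-2-en-1-yl)benzaldehyde | COCOc1cc(O)c(C=O)c(OCOC)c1CC=C(C)C
F15 | step 7 | 5,7-bis(methoxymethoxy)-6-(3-methylbut-2-en-1-yl)-3-(2,4,5-trimethoxyphenyl)-2-(trimethylsilyl)-4H-chromen-4-one | COCOc1cc2oc([Si](C)(C)C)c(-c3cc(OC)c(OC)cc3OC)c(=O)c2c(OCOC)c1CC=C(C)C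
F16 | step 7 | 5,7-bis(methoxymethoxy)-6-(3-methylbut-2-en-1-yl)-3-(2,4,5-trimethoxyphenyl)-4H-chromen-4-one | COCOc1cc2occ(-c3cc(OC)c(OC)cc3OC)c(=O)c2c(OCOC)c1CC=C(C)C
F17 | step 7 | 5,7-dihydroxy-6-(3-methylbut-2-en-1-yl)-3-(2,4,5-trimethoxyphenyl)-4H-chromen-4-one | COc1cc(OC)c(-c2coc3cc(O)c(CC=C(C)C)c(O)c3c2=O)cc1OC
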